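Start at the late end of the summer run: from 4.00 h to 30.0 h the substrate barely moves, and at the last reading it stands at 46.5% with target at 0.4%.

| setting | midnight | summer | zeta | epsilon | delta | theta | beta |
|---|---|---|---|---|---|---|---|
| substrate | 6.8 mM | 57 mM | 5.0 mM | 10 mM | 20 mM | 15 mM | 40 mM |
| reagent | 15 mM | 15 mM | 15.0 mM | 15.0 mM | 15.0 mM | 15.0 mM | 15.0 mM |
| initiator | 100 µM | 100 µM | 100 µM | 100 µM | 100 µM | 100 µM | 100 µM |
| temperature | 45 °C | 60 °C | 60 °C | 60 °C | 60 °C | 60 °C | 60 °C |
| remark | run made earlier | run made earlier |  |  |  |  |  |
| time |  |  | 30 h | 30 h | 30 h | 30 h | 30 h |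

- midnight (time / h: target / %, substrate / %): 8.00: 95.0, 0; 15.0: 95.2, 0; 25.0: 95.6, 0.3; 30.0: 95.8, 0; 40.0: 93.3, 1.0; 48.0: 94.8, 0; 60.0: 96.4, 0.2
- summer (time / h: target / %, substrate / %): 4.00: 1.4, 47.0; 8.00: 0, 49.4; 12.0: 0, 46.8; 15.0: 0.8, 49.4; 20.0: 1.0, 44.4; 25.0: 0, 48.0; 30.0: 0.4, 46.5

(standard deviation of a reading: 1 percentage point)



- ranking by amount of target, in percent of the substrate charged, from high to low, at 30 h (zeta / epsilon / delta / theta / beta)
- the amount of target, in percent of the substrate charged of the flask you put first, at 30 h
- the amount of target, in percent of the substrate charged of the flask you put last, at 30 h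

Open the books on the summer run. Substrate consumed is 30.5 mM against 15 mM of reagent charged, a reading of 2.03 substrate per reagent. Take reagent as the limiting reagent, and take two substrate as the most one reagent can carry. For the new flasks, this gives a reagent capacity of 30.0 mM, the substrate their reagent charge can consume.

Now book each mole of reagent, as my own reckoning. Entry one is reagent ending in target, with one substrate each. Entry two is reagent in the unseen form of the summer run, with two substrate each. Where substrate exceeds reagent and both are used up, the entries close with c(target) = capacity − c(substrate).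

For delta this books 10.0 mM of target, or 50.0% of its substrate. Beta is charged above capacity, so its target entry is zero and 25.0% of its substrate stays. Zeta, epsilon and theta hold no more substrate than reagent, so the books don't separate them. Rank them by substrate. The midnight run, cooler and with reagent in excess, reads 95.8% at 30.0 h and shows no substrate at 8.00 h, so take time as ample.

The forecast calls this “a stoichiometric limit rather than a kinetic one”. It gives zeta > epsilon > theta > delta > beta, with 95% at the top and 0.4% at the bottom, where my books put zero.

The flasks give zeta > epsilon > theta > delta > beta: zeta 97.3%, epsilon 94.7%, theta 88.4%, delta 50.7%, beta 0.00949%.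

    2 second chain carrier → ended chains (k = 3.80 × 10⁷ /M/s, Ea = 21.0 kJ/mol)
    reagent + first chain carrier → target + second chain carrier (k = 3.20 × 10⁷ /M/h, Ea = 45.0 kJ/mol)
    substrate + target → side product (k = 25.0 /M/h, Ea = 52.0 kJ/mol)
    initiator → 2 initiating radical (k = 0.0600 /h, Ea = 106 kJ/mol)
    reagent + by-product ⇌ idle adduct, settled at all times (K = 9500 /M, ΔH = −37.0 kJ/mol)
    substrate + initiating radical → capped initiator + first chain carrier (k = 1.60 × 10⁵ /M/s, Ea = 10.0 kJ/mol)
    substrate + second chain carrier → by-product + first chain carrier (k = 1.90 × 10⁵ /M/s, Ea = 26.0 kJ/mol)
    (constants at 60 °C)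

Look at beta: depletion of reagent is the main reason its target is missing. With that depletion taken away and reagent held at its charge, the same flask gives 82.9% of target instead of 0.00949%. Beta ends with reagent at 0% and substrate at 24.6%, as booked against its capacity of 30.0 mM, and side product, which counts as two substrate, is the unseen form at 75.0%. Apply the same books to a neighbour of zeta charged with 3.8 mM of reagent: capacity 7.60 mM books 52.0%. That neighbour gives 56.7% of target, with 3.30% of its substrate held as first chain carrier.

The earlier runs and the new flask were computed with constants of no real substance, noise included.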